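## Retrosynthetic overview

1. The strategy rests on the carbocycle C1–C5 (C1 ketone, C2=C3 alkene, C4 secondary carbinol, C5 tertiary carbinol carrying the C6 acetoxy side chain). It is an isomer of a 6‑oxy‑2H‑pyran‑3(6H)‑one whose ring oxygen is the future C5 hydroxyl and whose acetal oxygen is the future O4.
2. Target 17 comes from the protected cyclopentenone 14 (O4 silyl, O6 PMB) by PMB removal, acetylation of O6 and desilylation.
3. The only ring is closed once, by forming C4–C5 in an Et3N/MgBr2 ring contraction of silyloxypyranone 11 to 14.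
4. Pyranone 11 comes from Achmatowicz oxidation and lactol silylation of furyl carbinol 8, made from furan and aldehyde 5.
5. Aldehyde 5 carries the only imported stereocentre (C6). It comes from (S)‑tetradecane‑1,2‑diol, obtained by hydrolytic kinetic resolution of racemic 1,2‑epoxytetradecane.

Key step: step 8

Remark on the chemistry: the (R,R) salen–cobalt complex is taken to hydrolyse the (S)‑oxirane, as for other 2‑alkyloxiranes; C5 is written 5R in 14–16 and 5S in 17 only because the CIP ranking of C4 and C6 changes when silicon leaves O4, no bond at C5 being touched.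

## Route

Step 1
Reactants: 1 rac‑1,2‑epoxytetradecane
Product: 2 (S)‑tetradecane‑1,2‑diol
Conditions: (R,R)‑(salen)Co(OAc) [salen = N,N'‑bis(3,5‑di‑tert‑butylsalicylidene)‑1,2‑cyclohexanediaminate; trivalent cobalt] (0.5 mol%), H2O (0.45 equiv), THF, 0 °C → rt; diol separated from the unreacted epoxide and recrystallised
Reagents that add atoms: water, O
Why: Hydrolytic kinetic resolution with a chiral salen cobalt complex: the (R,R) catalyst delivers hydroxide to the terminal carbon of the (S)‑oxirane only, so C2 is not touched and the (S)‑diol is obtained by selection between the enantiomers of 1, with recrystallisation available to raise its enantiomeric purity.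

Step 2
Reactants: 2 (S)‑tetradecane‑1,2‑diol
Product: 3 (4S)‑4‑dodecyl‑2‑(4‑methoxyphenyl)‑1,3‑dioxolane (both C2 epimers)
Conditions: 4‑MeOC6H4CH(OMe)2, PPTS (cat.), CH2Cl2, rt
Reagents that add atoms: 4‑methoxybenzaldehyde dimethyl acetal, COC(OC)c1ccc(OC)cc1
Why: Acid‑catalysed transacetalisation of a 1,2‑diol to its five‑membered p‑methoxybenzylidene acetal, driven by loss of methanol; the new acetal carbon forms as a mixture that is removed in the next step.

Step 3
Reactants: 3 (4S)‑4‑dodecyl‑2‑(4‑methoxyphenyl)‑1,3‑dioxolane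
Product: 4 (2S)‑2‑(4‑methoxybenzyloxy)tetradecan‑1‑ol
Conditions: i‑Bu2AlH (3 equiv), CH2Cl2, −78 → 0 °C; Rochelle salt work‑up
Reagents that add atoms: none
Why: Regioselective reductive opening of a benzylidene‑type acetal: the aluminium Lewis acid binds the less hindered primary oxygen, that C–O bond ionises and hydride is delivered to the benzylic carbon, which leaves the PMB group on the secondary oxygen and the C2 configuration unchanged.

Step 4
Reactants: 4 (2S)‑2‑(4‑methoxybenzyloxy)tetradecan‑1‑ol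
Product: 5 (2S)‑2‑(4‑methoxybenzyloxy)tetradecanal
Conditions: TEMPO (10 mol%), PhI(OAc)2 (1.1 equiv), CH2Cl2, rt; used at once
Reagents that add atoms: none
Why: TEMPO‑catalysed oxidation with PhI(OAc)2 as terminal oxidant (oxoammonium mechanism) stops at the aldehyde under nearly neutral conditions, so the enolisable alpha‑alkoxy stereocentre is not epimerised and the PMB ether is not attacked.

Step 5
Reactants: 5 (2S)‑2‑(4‑methoxybenzyloxy)tetradecanal, 6 furan
Product: 8 (2S)‑1‑(furan‑2‑yl)‑2‑(4‑methoxybenzyloxy)tetradecan‑1‑ol (both C1 epimers), via 2‑furyllithium 7 (not isolated)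
Conditions: furan (1.5 equiv), n‑BuLi, THF, −78 → 0 °C; then 5, −78 °C; then H2O
Reagents that add atoms: none
Why: Lithiation of furan at C2 and 1,2‑addition of the aryllithium to the aldehyde at low temperature; the new carbinol centre forms as a mixture of epimers, which is accepted because this carbon becomes the enolisable ring carbon next to the pyranone ketone and is erased in step 8.

Step 6
Reactants: 8 (2S)‑1‑(furan‑2‑yl)‑2‑(4‑methoxybenzyloxy)tetradecan‑1‑ol
Product: 10 6‑hydroxy‑2‑[(1S)‑1‑(4‑methoxybenzyloxy)tridecyl]‑2H‑pyran‑3(6H)‑one (all four ring isomers), via (Z)‑ene‑dione 9 (not isolated)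
Conditions: NBS (1.05 equiv), NaHCO3 (2 equiv), THF/H2O (4:1), 0 °C
Reagents that add atoms: water, O
Why: Achmatowicz rearrangement: bromonium attack on the furan and addition of water give a 2,5‑dihydrofuran that opens to the (Z)‑ene‑dione 9, whose carbinol hydroxyl adds to the aldehyde to close the six‑membered lactol; furan is far more reactive towards NBS than the anisyl ring, and the new hemiacetal carbon forms as a mixture that converges later.

Step 7
Reactants: 10 6‑hydroxy‑2‑[(1S)‑1‑(4‑methoxybenzyloxy)tridecyl]‑2H‑pyran‑3(6H)‑one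
Product: 11 6‑(tert‑butyldimethylsilyloxy)‑2‑[(1S)‑1‑(4‑methoxybenzyloxy)tridecyl]‑2H‑pyran‑3(6H)‑one (all four ring isomers)
Conditions: TBSCl (1.3 equiv), imidazole (2 equiv), CH2Cl2, 0 °C
Reagents that add atoms: tert‑butyldimethylsilyl chloride, CC(C)(C)[Si](C)(C)Cl
Why: Silylation of the only free hydroxyl, the lactol OH, locks the pyranone as its silyl acetal and places a poor leaving group on the anomeric carbon, so that base in the next step enolises next to the ketone instead of ionising to an oxidopyrylium; no stereocentre needs control because all four ring isomers converge in step 8.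

Step 8
Reactants: 11 6‑(tert‑butyldimethylsilyloxy)‑2‑[(1S)‑1‑(4‑methoxybenzyloxy)tridecyl]‑2H‑pyran‑3(6H)‑one
Product: 14 (4S,5R)‑4‑(tert‑butyldimethylsilyloxy)‑5‑hydroxy‑5‑[(1S)‑1‑(4‑methoxybenzyloxy)tridecyl]cyclopent‑2‑en‑1‑one, via magnesium pyranone enolate 12 (not isolated), via open‑chain dienolate ketone 13 (not isolated)
Conditions: MgBr2·OEt2 (2 equiv), Et3N (3 equiv), CH2Cl2, −20 °C → rt; then aq. NH4Cl
Reagents that add atoms: none
Why: Proposed new method: Et3N deprotonates the Mg‑bound pyranone next to the ketone (soft enolisation), the resulting 2H‑pyran enolate 12 opens by thermal 6π retro‑electrocyclisation to the cis‑dienolate ketone 13, and the silyloxy‑bearing terminus of 13 adds to the side‑chain ketone to form C4–C5, the closest known reaction type being the Et3N‑mediated contraction of 2‑unsubstituted 6‑alkoxy‑ and 6‑silyloxy‑2H‑pyran‑3(6H)‑ones to trans‑4‑oxy‑5‑hydroxycyclopent‑2‑enones, extended here to a ketone acceptor, a tertiary carbinol and Mg control. The carbocycle closes in what is formally a 5‑(enolendo)‑exo‑trig vinylogous aldol addition and is better described as a thermal conrotatory 4π electrocyclisation of a 1,2‑dioxido‑5‑silyloxypentadienyl system, the ketone twisting out of the dienolate plane. C5 is set by the C6 stereocentre through one Mg2+ bound at once to the enolate oxygen, the ketone oxygen and the PMB ether oxygen, so that the C4 terminus reaches the ketone face on the side of the C6 hydrogen (Cram‑chelate sense, which gives 5R in 14), whereas Felkin–Anh approach would give the C5 epimer. C4 is set by the conrotation: the silyloxy group sits outside on the E enol ether (outward rotation in the ring opening) and the ketone oxygen is held outside, s‑cis to the enolate oxygen, by the same chelate, so the two oxygens end up trans. The step needs the 4,5‑trans and the chelate diastereomer, which the chelating PMB ether, MgBr2 and a non‑coordinating solvent are there to secure, and because both ring stereocentres of 11 are erased in 13 all four isomers of 11 converge.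

Step 9
Reactants: 14 (4S,5R)‑4‑(tert‑butyldimethylsilyloxy)‑5‑hydroxy‑5‑[(1S)‑1‑(4‑methoxybenzyloxy)tridecyl]cyclopent‑2‑en‑1‑one
Product: 15 (4S,5R)‑4‑(tert‑butyldimethylsilyloxy)‑5‑hydroxy‑5‑[(1S)‑1‑hydroxytridecyl]cyclopent‑2‑en‑1‑one
Conditions: DDQ (1.5 equiv), CH2Cl2/pH 7 buffer (10:1), 0 °C → rt
Reagents that add atoms: none
Why: Oxidative cleavage of a p‑methoxybenzyl ether: DDQ abstracts hydride from the electron‑rich benzylic position and water hydrolyses the oxocarbenium ion, while the silyl ether, the enone and the tertiary alcohol are inert to the quinone; no stereocentre is touched.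

Step 10
Reactants: 15 (4S,5R)‑4‑(tert‑butyldimethylsilyloxy)‑5‑hydroxy‑5‑[(1S)‑1‑hydroxytridecyl]cyclopent‑2‑en‑1‑one
Product: 16 (4S,5R)‑5‑[(1S)‑1‑acetoxytridecyl]‑4‑(tert‑butyldimethylsilyloxy)‑5‑hydroxycyclopent‑2‑en‑1‑one
Conditions: Ac2O (3 equiv), pyridine, CH2Cl2, 0 °C → rt
Reagents that add atoms: acetic anhydride, CC(=O)OC(C)=O
Why: Chemoselective O‑acylation: the secondary C6 hydroxyl is acetylated, whereas the tertiary C5 hydroxyl, hindered and hydrogen‑bonded to the ketone, does not react in the absence of DMAP; no stereocentre is touched.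

Step 11
Reactants: 16 (4S,5R)‑5‑[(1S)‑1‑acetoxytridecyl]‑4‑(tert‑butyldimethylsilyloxy)‑5‑hydroxycyclopent‑2‑en‑1‑one
Product: 17 (4S,5S)‑5‑[(1S)‑1‑acetoxytridecyl]‑4,5‑dihydroxycyclopent‑2‑en‑1‑one
Conditions: HF·pyridine, pyridine, THF, 0 °C → rt
Reagents that add atoms: none
Why: Fluoride‑driven cleavage of the Si–O bond under buffered acidic conditions, which avoid the free alkoxide that would start acetyl migration or retro‑aldol opening of the alpha‑ketol; no stereocentre is touched.

## Compound list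

1 | rac‑1,2‑epoxytetradecane | CCCCCCCCCCCCC1CO1 | starting material
2 | (S)‑tetradecane‑1,2‑diol | CCCCCCCCCCCC[C@H](O)CO | intermediate
3 | (4S)‑4‑dodecyl‑2‑(4‑methoxyphenyl)‑1,3‑dioxolane (both C2 epimers) | CCCCCCCCCCCC[C@H]1COC(c2ccc(OC)cc2)O1 | intermediate
4 | (2S)‑2‑(4‑methoxybenzyloxy)tetradecan‑1‑ol | CCCCCCCCCCCC[C@H](OCc1ccc(OC)cc1)CO | intermediate
5 | (2S)‑2‑(4‑methoxybenzyloxy)tetradecanal | CCCCCCCCCCCC[C@H](OCc1ccc(OC)cc1)C=O | intermediate
6 | furan | c1ccoc1 | starting material
7 | 2‑furyllithium (not isolated) | [Li]c1ccco1 | intermediate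
8 | (2S)‑1‑(furan‑2‑yl)‑2‑(4‑methoxybenzyloxy)tetradecan‑1‑ol (both C1 epimers) | CCCCCCCCCCCC[C@H](OCc1ccc(OC)cc1)C(O)c1ccco1 | intermediate
9 | (2Z,6S)‑5‑hydroxy‑6‑(4‑methoxybenzyloxy)‑4‑oxooctadec‑2‑enal (both C5 epimers; not isolated) | CCCCCCCCCCCC[C@H](OCc1ccc(OC)cc1)C(O)C(=O)/C=C\C=O | intermediate
10 | 6‑hydroxy‑2‑[(1S)‑1‑(4‑methoxybenzyloxy)tridecyl]‑2H‑pyran‑3(6H)‑one (all four ring isomers) | CCCCCCCCCCCC[C@H](OCc1ccc(OC)cc1)C1OC(O)C=CC1=O | intermediate
11 | 6‑(tert‑butyldimethylsilyloxy)‑2‑[(1S)‑1‑(4‑methoxybenzyloxy)tridecyl]‑2H‑pyran‑3(6H)‑one (all four ring isomers) | CCCCCCCCCCCC[C@H](OCc1ccc(OC)cc1)C1OC(O[Si](C)(C)C(C)(C)C)C=CC1=O | intermediate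
12 | bromomagnesium enolate of 11, a 3‑oxido‑2H‑pyran with the side chain on the enolate carbon (both epimers at the silyloxy carbon; not isolated) | CCCCCCCCCCCC[C@H](OCc1ccc(OC)cc1)C1=C(O[Mg]Br)C=CC(O[Si](C)(C)C(C)(C)C)O1 | intermediate
13 | bromomagnesium (6S)‑1‑(tert‑butyldimethylsilyloxy)‑6‑(4‑methoxybenzyloxy)‑5‑oxooctadeca‑1,3‑dien‑4‑olate, E enol ether, ketone carbon and C2 cis on the C3=C4 bond (not isolated) | CCCCCCCCCCCC[C@H](OCc1ccc(OC)cc1)C(=O)/C(O[Mg]Br)=C\C=C\O[Si](C)(C)C(C)(C)C | intermediate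
14 | (4S,5R)‑4‑(tert‑butyldimethylsilyloxy)‑5‑hydroxy‑5‑[(1S)‑1‑(4‑methoxybenzyloxy)tridecyl]cyclopent‑2‑en‑1‑one | CCCCCCCCCCCC[C@H](OCc1ccc(OC)cc1)[C@]1(O)C(=O)C=C[C@@H]1O[Si](C)(C)C(C)(C)C | intermediate
15 | (4S,5R)‑4‑(tert‑butyldimethylsilyloxy)‑5‑hydroxy‑5‑[(1S)‑1‑hydroxytridecyl]cyclopent‑2‑en‑1‑one | CCCCCCCCCCCC[C@H](O)[C@]1(O)C(=O)C=C[C@@H]1O[Si](C)(C)C(C)(C)C | intermediate
16 | (4S,5R)‑5‑[(1S)‑1‑acetoxytridecyl]‑4‑(tert‑butyldimethylsilyloxy)‑5‑hydroxycyclopent‑2‑en‑1‑one | CCCCCCCCCCCC[C@H](OC(C)=O)[C@]1(O)C(=O)C=C[C@@H]1O[Si](C)(C)C(C)(C)C | intermediate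
17 | (4S,5S)‑5‑[(1S)‑1‑acetoxytridecyl]‑4,5‑dihydroxycyclopent‑2‑en‑1‑one | CCCCCCCCCCCC[C@H](OC(C)=O)[C@]1(O)C(=O)C=C[C@@H]1O | target

## Step count

Total step count: 11.
Longest linear sequence: 11 steps (1 → 17); furan 6 enters at step 5.

## Steps most likely to fail

**Step 8 (proposed new method).** Three processes could defeat it:
- E1cB loss of the PMB‑oxy group from the pyranone enolate before the ring opens;
- ionisation of the silyl acetal by the Lewis acid;
- closure without control, either from the Felkin face (C5 epimer) or with the ketone oxygen inside (4,5‑cis).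

The fallback uses known chemistry, sets out from 8 and returns at 14. It moves the C4–C5 closure to the furan oxidation level and brings in the C5 oxygen afterwards. Piancatelli rearrangement of 8 (Dy(OTf)3 cat., MeCN/H2O, 80 °C), the acid‑mediated conrotatory 4π closure of 2‑furylcarbinols, should give the trans product (4S,5S)‑4‑hydroxy‑5‑[(1S)‑1‑(4‑methoxybenzyloxy)tridecyl]cyclopent‑2‑en‑1‑one F1. Its (4R,5R) diastereomer is expected alongside, because the side chain is not expected to control C4. Silylation (TBSCl, imidazole, CH2Cl2) and chromatographic separation should give (4S,5R)‑4‑(tert‑butyldimethylsilyloxy)‑5‑[(1S)‑1‑(4‑methoxybenzyloxy)tridecyl]cyclopent‑2‑en‑1‑one F2. Kinetic deprotonation at C5 (KHMDS, THF, −78 °C) and oxidation of the enolate with 2‑(phenylsulfonyl)‑3‑phenyloxaziridine, on the face anti to the C4 silyloxy group, should place the C5 hydroxyl trans to O4 and give 14.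

**Step 11.** The hindered allylic silyl ether next to the quaternary carbon may be cleaved slowly, and acetyl migration from O6 to O5 or O4, or decomposition of the alpha‑ketol, may then compete. The fallback sets out from 14 and returns at 17; it takes the robust silyl group off before the acetate is present and carries O4 through the end game as a far more labile silyl ether.
- HF·pyridine on 14 should give (4S,5S)‑4,5‑dihydroxy‑5‑[(1S)‑1‑(4‑methoxybenzyloxy)tridecyl]cyclopent‑2‑en‑1‑one F4.
- TESCl and imidazole should silylate only the secondary hydroxyl and give (4S,5R)‑5‑hydroxy‑5‑[(1S)‑1‑(4‑methoxybenzyloxy)tridecyl]‑4‑(triethylsilyloxy)cyclopent‑2‑en‑1‑one F5.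
- DDQ in wet CH2Cl2 should give (4S,5R)‑5‑hydroxy‑5‑[(1S)‑1‑hydroxytridecyl]‑4‑(triethylsilyloxy)cyclopent‑2‑en‑1‑one F6.
- Ac2O and pyridine should give (4S,5R)‑5‑[(1S)‑1‑acetoxytridecyl]‑5‑hydroxy‑4‑(triethylsilyloxy)cyclopent‑2‑en‑1‑one F7.
- AcOH/THF/H2O at rt should release 17 without fluoride or base.

**Step 9.** The benzylic oxocarbenium ion may be trapped by the neighbouring tertiary hydroxyl instead of water, and the acetal so formed may be oxidised further to a p‑methoxybenzoate. The fallback sets out from 14 and returns at 15; it makes this diversion the intended path. DDQ in dry CH2Cl2 over 4 Å molecular sieves should convert 14 fully into the spiro p‑methoxybenzylidene acetal across O5 and O6 (mixture at the acetal carbon) F3. Mild hydrolysis of F3 (AcOH/THF/H2O, rt), under which the secondary TBS ether should survive, should then give 15.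

## Further compounds

F1 | step 8 | (4S,5S)‑4‑hydroxy‑5‑[(1S)‑1‑(4‑methoxybenzyloxy)tridecyl]cyclopent‑2‑en‑1‑one | CCCCCCCCCCCC[C@H](OCc1ccc(OC)cc1)[C@H]1C(=O)C=C[C@@H]1O
F2 | step 8 | (4S,5R)‑4‑(tert‑butyldimethylsilyloxy)‑5‑[(1S)‑1‑(4‑methoxybenzyloxy)tridecyl]cyclopent‑2‑en‑1‑one | CCCCCCCCCCCC[C@H](OCc1ccc(OC)cc1)[C@H]1C(=O)C=C[C@@H]1O[Si](C)(C)C(C)(C)C
F3 | step 9 | spiro p‑methoxybenzylidene acetal of diol 15 across O5 and O6 (mixture at the acetal carbon) | CCCCCCCCCCCC[C@@H]1OC(c2ccc(OC)cc2)O[C@]13C(=O)C=C[C@@H]3O[Si](C)(C)C(C)(C)C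
F4 | step 11 | (4S,5S)‑4,5‑dihydroxy‑5‑[(1S)‑1‑(4‑methoxybenzyloxy)tridecyl]cyclopent‑2‑en‑1‑one | CCCCCCCCCCCC[C@H](OCc1ccc(OC)cc1)[C@]1(O)C(=O)C=C[C@@H]1O
F5 | step 11 | (4S,5R)‑5‑hydroxy‑5‑[(1S)‑1‑(4‑methoxybenzyloxy)tridecyl]‑4‑(triethylsilyloxy)cyclopent‑2‑en‑1‑one | CCCCCCCCCCCC[C@H](OCc1ccc(OC)cc1)[C@]1(O)C(=O)C=C[C@@H]1O[Si](CC)(CC)CC
F6 | step 11 | (4S,5R)‑5‑hydroxy‑5‑[(1S)‑1‑hydroxytridecyl]‑4‑(triethylsilyloxy)cyclopent‑2‑en‑1‑one | CCCCCCCCCCCC[C@H](O)[C@]1(O)C(=O)C=C[C@@H]1O[Si](CC)(CC)CC
F7 | step 11 | (4S,5R)‑5‑[(1S)‑1‑acetoxytridecyl]‑5‑hydroxy‑4‑(triethylsilyloxy)cyclopent‑2‑en‑1‑one | CCCCCCCCCCCC[C@H](OC(C)=O)[C@]1(O)C(=O)C=C[C@@H]1O[Si](CC)(CC)CC
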